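The pyran ring of the catechin core is opened at C4–C4a and O1–C8a. Ring A is brought in as an aryne (from a 2-silylaryl triflate), and O1–C2–C3–C4 with both stereocentres as an open-chain anti chloro alcohol from an auxiliary-controlled glycolate aldol. In one operation the alkoxide adds to the aryne and the aryl anion so formed closes the ring on the primary chloride. The step exploits the 5,7,8a-oxygenation of ring A: the C5 oxygen next to C4a polarises the C4a–C8a triple bond, so O1 bonds to C8a and the carbanion appears at C4a. The acylphloroglucinol is then attached at C8 through a methoxymethyl handle, and hydrogenolysis ends the route.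

Key step: step 8

Assumption: in step 5 the (S)-configured 4-benzyl auxiliary is taken to deliver the 2R,3R anti adduct; should the facial sense prove opposite, the (R)-auxiliary is used and nothing else changes.

**Ring A: the aryne precursor**

Step 1
Reactants: 1 3,5-bis(benzyloxy)phenol
Product: 2 3,5-bis(benzyloxy)phenyl N-isopropylcarbamate
Conditions: i-PrNCO, Et3N (cat.), CH2Cl2, rt
Reagents that add atoms: isopropyl isocyanate CC(C)N=C=O
Why: Base-catalysed carbamoylation of the phenol with the isocyanate should give the N–H carbamate, which serves as ortho-directing group and as a phenol mask that is later removed under mild base.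

Step 2
Reactants: 2 3,5-bis(benzyloxy)phenyl N-isopropylcarbamate
Product: 8 3,5-bis(benzyloxy)-2-(methoxymethyl)-6-(trimethylsilyl)phenyl N-isopropylcarbamate, via N-silyl carbamate 3 (not isolated), via aryllithium 4 (not isolated), via N-silyl arylsilane 5 (not isolated), via second aryllithium 6 (not isolated), via N-silyl methoxymethyl arene 7 (not isolated)
Conditions: TBSOTf, TMEDA, Et2O, 0 °C to rt; n-BuLi, TMEDA, −78 °C; TMSCl; n-BuLi, TMEDA, −78 °C; MOMCl, −78 °C to rt; aq. NaHSO4
Reagents that add atoms: chlorotrimethylsilane C[Si](C)(C)Cl; chloromethyl methyl ether COCCl; tert-butyldimethylsilyl triflate CC(C)(C)[Si](C)(C)OS(=O)(=O)C(F)(F)F (silyl group of 3 to 7 only); n-butyllithium [Li]CCCC (lithium of 4 and 6 only)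
Why: Two directed ortho-metalations in one flask should work because the transiently N-silylated carbamate directs lithiation to the position between itself and a benzyloxy group, silylation of 4 leaves only the other carbamate-flanked position for the second lithiation, and 6 is alkylated by the chloromethyl ether; silicon goes in first so that no benzylic CH2OMe is present for lateral lithiation.

Step 3
Reactants: 8 3,5-bis(benzyloxy)-2-(methoxymethyl)-6-(trimethylsilyl)phenyl N-isopropylcarbamate
Product: 10 3,5-bis(benzyloxy)-2-(methoxymethyl)-6-(trimethylsilyl)phenyl trifluoromethanesulfonate, via phenol 9 (not isolated)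
Conditions: Et2NH, DBU, MeCN, 40 °C; then PhNTf2, rt
Reagents that add atoms: N-phenylbis(trifluoromethanesulfonimide) O=S(=O)(N(c1ccccc1)S(=O)(=O)C(F)(F)F)C(F)(F)F
Why: E1cB cleavage of the N–H carbamate by DBU (diethylamine scavenges the isocyanate) should unmask phenoxide 9, which is O-sulfonylated in the same flask (carbamate cleavage/triflation) without acid that would cleave the aryl–silicon bond.

**C2–C3–C4 fragment: the anti chloro alcohol**

Step 4
Reactants: 11 (S)-4-benzyl-1,3-oxazolidine-2-thione; 12 benzyloxyacetyl chloride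
Product: 13 (S)-4-benzyl-3-[2-(benzyloxy)acetyl]-1,3-oxazolidine-2-thione
Conditions: Et3N, CH2Cl2, 0 °C
Reagents that add atoms: none
Why: N-acylation of the oxazolidinethione by the acid chloride should give the glycolyl imide.

Step 5
Reactants: 13 (S)-4-benzyl-3-[2-(benzyloxy)acetyl]-1,3-oxazolidine-2-thione; 14 3,4-bis(benzyloxy)benzaldehyde
Product: 16 (S)-4-benzyl-3-[(2R,3R)-2-(benzyloxy)-3-[3,4-bis(benzyloxy)phenyl]-3-hydroxypropanoyl]-1,3-oxazolidine-2-thione, via titanium enolate 15 (not isolated)
Conditions: TiCl4, i-Pr2NEt, CH2Cl2, −78 °C; then 14 pre-mixed with TiCl4, −78 °C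
Reagents that add atoms: titanium tetrachloride Cl[Ti](Cl)(Cl)Cl (in 15 only)
Why: In this titanium-mediated anti-selective glycolate aldol the Z-enolate 15 should add through an open transition state to the Lewis-acid-complexed aldehyde, which gives the 2,3-anti relationship, while the benzyl group of the auxiliary shields one enolate face and so fixes both new centres as 2R,3R.

Step 6
Reactants: 16 the anti aldol adduct
Product: 17 (1R,2S)-2-(benzyloxy)-1-[3,4-bis(benzyloxy)phenyl]propane-1,3-diol
Conditions: NaBH4, THF/H2O, 0 °C to rt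
Reagents that add atoms: none
Why: Reductive cleavage of the activated imide by borohydride should release the primary alcohol and the auxiliary without touching either stereocenter.

Step 7
Reactants: 17 (1R,2S)-2-(benzyloxy)-1-[3,4-bis(benzyloxy)phenyl]propane-1,3-diol
Product: 19 (1R,2R)-2-(benzyloxy)-1-[3,4-bis(benzyloxy)phenyl]-3-chloropropan-1-ol, via primary mesylate 18 (not isolated)
Conditions: MsCl, 2,4,6-collidine, CH2Cl2, −10 °C; then LiCl, DMF, 45 °C
Reagents that add atoms: lithium chloride [Li+].[Cl-]; methanesulfonyl chloride CS(=O)(=O)Cl (in 18 only)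
Why: Chemoselective sulfonylation of the primary hydroxyl with a hindered pyridine base followed by SN2 displacement by chloride in the same flask should give the chloride and leave the secondary benzylic alcohol free (the descriptor at C2 changes only through ligand priority).

**Key step**

Step 8
Reactants: 10 3,5-bis(benzyloxy)-2-(methoxymethyl)-6-(trimethylsilyl)phenyl trifluoromethanesulfonate; 19 (1R,2R)-2-(benzyloxy)-1-[3,4-bis(benzyloxy)phenyl]-3-chloropropan-1-ol
Product: 23 (2R,3S)-3,5,7-tris(benzyloxy)-2-[3,4-bis(benzyloxy)phenyl]-8-(methoxymethyl)chromane, via potassium alkoxide 20 (not isolated), via aryne 21 (not isolated), via aryl potassium 22 (not isolated)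
Conditions: 19, KH, THF, 0 °C; then 10, KF, 18-crown-6, THF, 0 °C to rt
Reagents that add atoms: potassium hydride [K+].[H-] (potassium of 20 and 22 only)
Why: Proposed new method: fluoride removes the silyl group of 10 and triflate departs to give aryne 21; alkoxide 20, made beforehand with KH so that no O–H is left to protonate the aryl anion, adds through O1 to C8a, and aryl potassium 22, which carries its charge at C4a between two alkoxy groups, displaces the primary chloride at C4. The closest known reaction type is the fluoride-triggered aryne annulation in which a heteroatom nucleophile adds and the aryl anion is caught by a tethered electrophile (salicylate to xanthone), combined with a Parham-type cycloalkylation of an aryl carbanion; a γ-chloro alkoxide has not been used as the partner. The pyran ring closes in the 6-exo-tet mode. No stereocenter is formed, since C2 and C3 arrive with 19 and neither the C2–O nor the C3–O bond is broken, so the 2R,3S trans relationship is carried over. The step needs O-addition at C8a and not at C4a, which the C5 benzyloxy group should secure by inductively stabilising negative charge at the adjacent C4a (the usual polarisation of 3-alkoxyarynes), helped by potassium bridging to the CH2OMe oxygen; it also needs alkylation to outrun elimination and fragmentation, for which the chloride, inert toward the alkoxide at this temperature, and the exo geometry are chosen.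

**Acylphloroglucinol unit**

Step 9
Reactants: 24 2,4,6-trihydroxytoluene; 25 isobutyryl chloride
Product: 26 1-(2,4,6-trihydroxy-3-methylphenyl)-2-methylpropan-1-one
Conditions: AlCl3, PhNO2/CH2Cl2, 0 °C to rt
Reagents that add atoms: none
Why: Friedel–Crafts acylation should give a single ketone because the two free ring positions of 24 are equivalent.

Step 10
Reactants: 26 1-(2,4,6-trihydroxy-3-methylphenyl)-2-methylpropan-1-one
Product: 27 1-[4,6-bis(benzyloxy)-2-hydroxy-3-methylphenyl]-2-methylpropan-1-one
Conditions: BnBr (2.1 equiv), K2CO3, acetone, reflux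
Reagents that add atoms: benzyl bromide BrCc1ccccc1
Why: Williamson O-benzylation under weak base should alkylate the para hydroxyl and the less hindered ortho hydroxyl, while the hydroxyl flanked by methyl and acyl stays hydrogen-bonded to the carbonyl.

Step 11
Reactants: 27 1-[4,6-bis(benzyloxy)-2-hydroxy-3-methylphenyl]-2-methylpropan-1-one
Product: 28 1-[4,6-bis(benzyloxy)-2-methoxy-3-methylphenyl]-2-methylpropan-1-one
Conditions: MeI, K2CO3, DMF, 60 °C
Reagents that add atoms: iodomethane CI
Why: Williamson O-methylation of the one remaining, chelated hydroxyl should proceed under these more forcing conditions and places the methoxy group between methyl and acyl.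

Step 12
Reactants: 28 1-[4,6-bis(benzyloxy)-2-methoxy-3-methylphenyl]-2-methylpropan-1-one
Product: 29 1-(4,6-dihydroxy-2-methoxy-3-methylphenyl)-2-methylpropan-1-one
Conditions: H2 (1 atm), Pd/C, EtOAc/MeOH, rt
Reagents that add atoms: none
Why: Hydrogenolysis of the two benzyl ethers should give the free resorcinol, whose only unsubstituted ring carbon lies between the two hydroxyls.

**Union and deprotection**

Step 13
Reactants: 23 (2R,3S)-3,5,7-tris(benzyloxy)-2-[3,4-bis(benzyloxy)phenyl]-8-(methoxymethyl)chromane; 29 1-(4,6-dihydroxy-2-methoxy-3-methylphenyl)-2-methylpropan-1-one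
Product: 30 1-[3-({(2R,3S)-3,5,7-tris(benzyloxy)-2-[3,4-bis(benzyloxy)phenyl]chroman-8-yl}methyl)-2,4-dihydroxy-6-methoxy-5-methylphenyl]-2-methylpropan-1-one
Conditions: 29 (1.5 equiv), Sc(OTf)3 (10 mol %), CH2Cl2/MeNO2, 0 °C to rt
Reagents that add atoms: none
Why: In this Friedel–Crafts benzylation the Lewis acid should ionise the C8 benzylic methyl ether to a cation stabilised by O7, O1 and O5, which is captured by the single free, doubly hydroxyl-activated carbon of 29, far more readily than the C2–O1 bond can ionise.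

Step 14
Reactants: 30 the penta-O-benzyl coupling product
Product: 31 Pilosanol B
Conditions: H2 (1 atm), Pd(OH)2/C, THF/MeOH, rt
Reagents that add atoms: none
Why: Hydrogenolysis of the five benzyl ethers under neutral conditions should free the 3-, 5-, 7-, 3'- and 4'-hydroxyls while the diarylmethane, the hindered aryl ketone and the C2–O1 bond survive at atmospheric pressure.

**Compound list**

1 | 3,5-bis(benzyloxy)phenol | Oc1cc(OCc2ccccc2)cc(OCc2ccccc2)c1 | starting material
2 | 3,5-bis(benzyloxy)phenyl N-isopropylcarbamate | CC(C)NC(=O)Oc1cc(OCc2ccccc2)cc(OCc2ccccc2)c1 | intermediate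
3 | N-(tert-butyldimethylsilyl) derivative of 2 (formed in the flask) | CC(C)N(C(=O)Oc1cc(OCc2ccccc2)cc(OCc2ccccc2)c1)[Si](C)(C)C(C)(C)C | intermediate
4 | 2-lithio derivative of 3 (formed in the flask) | CC(C)N(C(=O)Oc1cc(OCc2ccccc2)cc(OCc2ccccc2)c1[Li])[Si](C)(C)C(C)(C)C | intermediate
5 | N-silyl 2-(trimethylsilyl) carbamate (formed in the flask) | CC(C)N(C(=O)Oc1cc(OCc2ccccc2)cc(OCc2ccccc2)c1[Si](C)(C)C)[Si](C)(C)C(C)(C)C | intermediate
6 | 6-lithio derivative of 5 (formed in the flask) | CC(C)N(C(=O)Oc1c([Li])c(OCc2ccccc2)cc(OCc2ccccc2)c1[Si](C)(C)C)[Si](C)(C)C(C)(C)C | intermediate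
7 | N-silyl derivative of 8 (formed in the flask) | CC(C)N(C(=O)Oc1c(COC)c(OCc2ccccc2)cc(OCc2ccccc2)c1[Si](C)(C)C)[Si](C)(C)C(C)(C)C | intermediate
8 | 3,5-bis(benzyloxy)-2-(methoxymethyl)-6-(trimethylsilyl)phenyl N-isopropylcarbamate | CC(C)NC(=O)Oc1c(COC)c(OCc2ccccc2)cc(OCc2ccccc2)c1[Si](C)(C)C | intermediate
9 | 3,5-bis(benzyloxy)-2-(methoxymethyl)-6-(trimethylsilyl)phenol (formed in the flask as its phenoxide) | COCc1c(OCc2ccccc2)cc(OCc2ccccc2)c([Si](C)(C)C)c1O | intermediate
10 | 3,5-bis(benzyloxy)-2-(methoxymethyl)-6-(trimethylsilyl)phenyl trifluoromethanesulfonate | COCc1c(OCc2ccccc2)cc(OCc2ccccc2)c([Si](C)(C)C)c1OS(=O)(=O)C(F)(F)F | intermediate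
11 | (S)-4-benzyl-1,3-oxazolidine-2-thione | S=C1N[C@@H](Cc2ccccc2)CO1 | starting material
12 | benzyloxyacetyl chloride | O=C(Cl)COCc1ccccc1 | starting material
13 | (S)-4-benzyl-3-[2-(benzyloxy)acetyl]-1,3-oxazolidine-2-thione | O=C(COCc1ccccc1)N1C(=S)OC[C@@H]1Cc1ccccc1 | intermediate
14 | 3,4-bis(benzyloxy)benzaldehyde | O=Cc1ccc(OCc2ccccc2)c(OCc2ccccc2)c1 | starting material
15 | trichlorotitanium Z-enolate of 13 (formed in the flask) | Cl[Ti](Cl)(Cl)O/C(=C\OCc1ccccc1)N1C(=S)OC[C@@H]1Cc1ccccc1 | intermediate
16 | (S)-4-benzyl-3-[(2R,3R)-2-(benzyloxy)-3-[3,4-bis(benzyloxy)phenyl]-3-hydroxypropanoyl]-1,3-oxazolidine-2-thione | O=C([C@H](OCc1ccccc1)[C@H](O)c1ccc(OCc2ccccc2)c(OCc2ccccc2)c1)N1C(=S)OC[C@@H]1Cc1ccccc1 | intermediate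
17 | (1R,2S)-2-(benzyloxy)-1-[3,4-bis(benzyloxy)phenyl]propane-1,3-diol | OC[C@H](OCc1ccccc1)[C@H](O)c1ccc(OCc2ccccc2)c(OCc2ccccc2)c1 | intermediate
18 | (2S,3R)-2-(benzyloxy)-3-[3,4-bis(benzyloxy)phenyl]-3-hydroxypropyl methanesulfonate (formed in the flask) | CS(=O)(=O)OC[C@H](OCc1ccccc1)[C@H](O)c1ccc(OCc2ccccc2)c(OCc2ccccc2)c1 | intermediate
19 | (1R,2R)-2-(benzyloxy)-1-[3,4-bis(benzyloxy)phenyl]-3-chloropropan-1-ol | O[C@H](c1ccc(OCc2ccccc2)c(OCc2ccccc2)c1)[C@@H](OCc1ccccc1)CCl | intermediate
20 | potassium alkoxide of 19 (formed in the flask) | [K+].[O-][C@H](c1ccc(OCc2ccccc2)c(OCc2ccccc2)c1)[C@@H](OCc1ccccc1)CCl | intermediate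
21 | 4,6-bis(benzyloxy)-3-(methoxymethyl)-1,2-didehydrobenzene, the aryne (formed in the flask) | COCC1=C(OCc2ccccc2)C=C(OCc2ccccc2)C#C1 | intermediate
22 | aryl potassium from O-addition of 20 to 21, metal at the future C4a (formed in the flask) | COCc1c(OCc2ccccc2)cc(OCc2ccccc2)c([K])c1O[C@H](c1ccc(OCc2ccccc2)c(OCc2ccccc2)c1)[C@@H](OCc1ccccc1)CCl | intermediate
23 | (2R,3S)-3,5,7-tris(benzyloxy)-2-[3,4-bis(benzyloxy)phenyl]-8-(methoxymethyl)chromane | COCc1c(OCc2ccccc2)cc(OCc2ccccc2)c2c1O[C@H](c1ccc(OCc3ccccc3)c(OCc3ccccc3)c1)[C@@H](OCc1ccccc1)C2 | intermediate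
24 | 2,4,6-trihydroxytoluene | Cc1c(O)cc(O)cc1O | starting material
25 | isobutyryl chloride | CC(C)C(=O)Cl | starting material
26 | 1-(2,4,6-trihydroxy-3-methylphenyl)-2-methylpropan-1-one | CC(C)C(=O)c1c(O)cc(O)c(C)c1O | intermediate
27 | 1-[4,6-bis(benzyloxy)-2-hydroxy-3-methylphenyl]-2-methylpropan-1-one | CC(C)C(=O)c1c(O)c(C)c(OCc2ccccc2)cc1OCc1ccccc1 | intermediate
28 | 1-[4,6-bis(benzyloxy)-2-methoxy-3-methylphenyl]-2-methylpropan-1-one | CC(C)C(=O)c1c(OC)c(C)c(OCc2ccccc2)cc1OCc1ccccc1 | intermediate
29 | 1-(4,6-dihydroxy-2-methoxy-3-methylphenyl)-2-methylpropan-1-one | CC(C)C(=O)c1c(OC)c(C)c(O)cc1O | intermediate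
30 | 1-[3-({(2R,3S)-3,5,7-tris(benzyloxy)-2-[3,4-bis(benzyloxy)phenyl]chroman-8-yl}methyl)-2,4-dihydroxy-6-methoxy-5-methylphenyl]-2-methylpropan-1-one | COc1c(C)c(O)c(Cc2c(OCc3ccccc3)cc(OCc3ccccc3)c3c2O[C@H](c2ccc(OCc4ccccc4)c(OCc4ccccc4)c2)[C@@H](OCc2ccccc2)C3)c(O)c1C(=O)C(C)C | intermediate
31 | Pilosanol B | COc1c(C)c(O)c(Cc2c(O)cc(O)c3c2O[C@H](c2ccc(O)c(O)c2)[C@@H](O)C3)c(O)c1C(=O)C(C)C | target

**Count**

Total steps: 14. Longest linear sequence: 7 steps (steps 4, 5, 6, 7, 8, 13, 14).

**Steps most likely to fail**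

1. Step 8 (proposed new method). The aryl anion may be protonated before it reaches the chloride, the γ-chloro alkoxide may eliminate or fragment before the aryne is available, or the alkoxide may add at the aryne carbon next to the benzyloxy group. The fallback sets out from 10 and comes back at 23. 10 is treated with CsF in MeCN in the presence of (E)-3-[3,4-bis(benzyloxy)phenyl]prop-2-enal F1 (one Wittig step from 14 with (triphenylphosphoranylidene)acetaldehyde). This is the known aryne/enal chromene synthesis: the aryne adds across the C=O bond, again with oxygen at C8a, the benzoxete opens to an ortho-quinone methide and 6π-electrocyclisation should give racemic 5,7-bis(benzyloxy)-2-[3,4-bis(benzyloxy)phenyl]-8-(methoxymethyl)-2H-chromene F2, with the same two bonds formed in one operation. Hydroboration–oxidation (BH3·SMe2; then NaOH, H2O2) anti to the C2 aryl group should give the 2,3-trans alcohol as a racemate, from which (2R,3S)-5,7-bis(benzyloxy)-2-[3,4-bis(benzyloxy)phenyl]-8-(methoxymethyl)chroman-3-ol F3 is separated on a chiral stationary phase. O-Benzylation (NaH, BnBr, DMF) returns to 23.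

2. Step 5. Anti selectivity may erode with the aromatic aldehyde, or the electron-rich benzylic titanium alkoxide may ionise under excess Lewis acid. The fallback sets out from 14 and comes back at 17. A Mukaiyama aldol of 14 with (Z)-2-(benzyloxy)-1-(ethylthio)-1-(trimethylsilyloxy)ethene F4 is promoted by Sn(OTf)2, a chiral 2-(aminomethyl)pyrrolidine diamine (antipode chosen for the 2R,3R series) and Bu2Sn(OAc)2 in CH2Cl2 at −78 °C. It is anti-selective for benzyloxy ketene acetals through an open transition state and should give S-ethyl (2R,3R)-2-(benzyloxy)-3-[3,4-bis(benzyloxy)phenyl]-3-hydroxypropanethioate F5. LiAlH4 reduction in THF then gives 17.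

3. Step 2. The second lithiation may stall, the second aryllithium may be consumed by residual chlorosilane, or a benzyl ether may be deprotonated at its benzylic carbon and rearrange. The fallback sets out from 1 and comes back at 10, replacing steps 1 to 3, with silicon placed by halogen–metal exchange instead of deprotonation. Magnesium-mediated ortho-formylation of 1 (MgCl2, Et3N, paraformaldehyde, MeCN, reflux) should give 2,4-bis(benzyloxy)-6-hydroxybenzaldehyde F6. NaBH4 reduction followed by MeOH with catalytic acid should give 3,5-bis(benzyloxy)-2-(methoxymethyl)phenol F7. Ortho-selective bromination (NBS, cat. i-Pr2NH, CH2Cl2) should give 3,5-bis(benzyloxy)-2-bromo-6-(methoxymethyl)phenol F8. O-Silylation with HMDS, then n-BuLi at −78 °C (bromine–lithium exchange and O-to-C silyl shift, retro-Brook), then Tf2O gives 10.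

Further compounds
F1 | step 8 | (E)-3-[3,4-bis(benzyloxy)phenyl]prop-2-enal | O=C/C=C/c1ccc(OCc2ccccc2)c(OCc2ccccc2)c1
F2 | step 8 | racemic 5,7-bis(benzyloxy)-2-[3,4-bis(benzyloxy)phenyl]-8-(methoxymethyl)-2H-chromene | COCc1c(OCc2ccccc2)cc(OCc2ccccc2)c2c1OC(c1ccc(OCc3ccccc3)c(OCc3ccccc3)c1)C=C2
F3 | step 8 | (2R,3S)-5,7-bis(benzyloxy)-2-[3,4-bis(benzyloxy)phenyl]-8-(methoxymethyl)chroman-3-ol | COCc1c(OCc2ccccc2)cc(OCc2ccccc2)c2c1O[C@H](c1ccc(OCc3ccccc3)c(OCc3ccccc3)c1)[C@@H](O)C2
F4 | step 5 | (Z)-2-(benzyloxy)-1-(ethylthio)-1-(trimethylsilyloxy)ethene | CCS/C(O[Si](C)(C)C)=C\OCc1ccccc1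
F5 | step 5 | S-ethyl (2R,3R)-2-(benzyloxy)-3-[3,4-bis(benzyloxy)phenyl]-3-hydroxypropanethioate | CCSC(=O)[C@H](OCc1ccccc1)[C@H](O)c1ccc(OCc2ccccc2)c(OCc2ccccc2)c1
F6 | step 2 | 2,4-bis(benzyloxy)-6-hydroxybenzaldehyde | O=Cc1c(O)cc(OCc2ccccc2)cc1OCc1ccccc1
F7 | step 2 | 3,5-bis(benzyloxy)-2-(methoxymethyl)phenol | COCc1c(O)cc(OCc2ccccc2)cc1OCc1ccccc1
F8 | step 2 | 3,5-bis(benzyloxy)-2-bromo-6-(methoxymethyl)phenol | COCc1c(O)c(Br)c(OCc2ccccc2)cc1OCc1ccccc1
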